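**Assumption:** the pseudo-enantiomer of the squaramide in step 6 is chosen so that the R,R trione 16 is formed, as checked in the first run.

Ring letters used below: ring A = cyclohexenedione, ring B = hydroquinone, ring C = bridging methylcyclohexene.

## Retrosynthetic overview

1. Target ⇒ tertiary α-ketol 18. The last bond is quaternary bridgehead C–vinyl C: the ketol is ionised to an α-carbonyl cation (enolonium-type, as its acyl ortho-quinone methide) and trapped by a tethered vinylsilane. This closes ring C and fixes the alkene position.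
2. 18 ⇒ trione 16. The five-membered ring comes from a phenoxide ortho-aldol onto the 1,2-dione carbonyl.
3. 16 ⇒ hydroxyquinone 7 + sulfone 14. The prenylated quaternary carbon–benzylic carbon bond is made by catalytic asymmetric addition to an ortho-quinone methide, which sets both stereocentres.
4. 7 ⇐ 1,2,4-trimethoxybenzene + prenyl bromide; 14 ⇐ 2,5-dihydroxybenzaldehyde + methallyltrimethylsilane.
5. Ring order: rings A and B come preformed from aromatics, then the five-membered ring, then ring C.

## Route

**Step 1**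
Reactants: 1 1,2,4-trimethoxybenzene; 2 1-bromo-3-methylbut-2-ene (prenyl bromide)
Product: 4 1,2,4-trimethoxy-3-(3-methylbut-2-en-1-yl)benzene, via (2,3,6-trimethoxyphenyl)lithium 3 (not isolated)
Conditions: n-BuLi, TMEDA, THF, 0 °C; then CuBr·SMe2 (10 mol%), 2, −78 °C → rt
Reagents that add atoms: none
Why: Directed ortho-metalation occurs at the carbon flanked by two methoxy groups, and copper-catalysed SN2 allylation of the aryllithium keeps the prenyl group linear.

**Step 2**
Reactants: 4 1,2,4-trimethoxy-3-(3-methylbut-2-en-1-yl)benzene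
Product: 5 2-methoxy-3-(3-methylbut-2-en-1-yl)cyclohexa-2,5-diene-1,4-dione
Conditions: (NH4)2Ce(NO3)6 (2.5 equiv), MeCN/H2O, 0 °C
Reagents that add atoms: water O
Why: Oxidative demethylation of the para-dimethoxy pair by (NH4)2Ce(NO3)6 gives the para-quinone and leaves the third methoxy group as a vinylogous ester, while the isolated prenyl alkene is untouched.

**Step 3**
Reactants: 5 2-methoxy-3-(3-methylbut-2-en-1-yl)cyclohexa-2,5-diene-1,4-dione
Product: 7 2-hydroxy-3-(3-methylbut-2-en-1-yl)cyclohexa-2,5-diene-1,4-dione, via sodium enolate 6 (not isolated)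
Conditions: 2 M NaOH, MeOH/H2O, 0 °C, N2, 20 min; then 1 M HCl
Reagents that add atoms: sodium hydroxide [Na+].[OH-]
Why: Addition–elimination hydrolysis of the vinylogous methyl ester (the 2-methoxynaphthoquinone-to-lawsone reaction) gives the acidic hydroxyquinone, whose prenylated ring carbon is a soft carbon nucleophile.

**Step 4**
Reactants: 8 2,5-dihydroxybenzaldehyde
Product: 9 2-hydroxy-5-{[tri(propan-2-yl)silyl]oxy}benzaldehyde
Conditions: i-Pr3SiCl (1.05 equiv), imidazole, CH2Cl2, 0 °C
Reagents that add atoms: chlorotri(propan-2-yl)silane CC(C)[Si](Cl)(C(C)C)C(C)C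
Why: Selective O-silylation takes the 5-hydroxyl because the 2-hydroxyl is hydrogen-bonded to the aldehyde; blocking this phenol stops the later ortho-quinone methide from tautomerising to an alkylquinone.

**Step 5**
Reactants: 9 2-hydroxy-5-{[tri(propan-2-yl)silyl]oxy}benzaldehyde; 10 trimethyl(2-methylprop-2-en-1-yl)silane
Product: 14 racemic 2-[(3Z)-3-methyl-1-(4-methylbenzenesulfonyl)-4-(trimethylsilyl)but-3-en-1-yl]-4-{[tri(propan-2-yl)silyl]oxy}phenol, via lithiated allylsilane 11 (not isolated), via sodium phenoxide 12 (not isolated), via racemic benzylic alcohol 13 (not isolated)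
Conditions: 10, s-BuLi, TMEDA, THF, −78 °C; 9, NaH, THF, 0 °C, then added to 11, −78 → −20 °C; aq NH4Cl; crude 13, p-TolSO2H, CH2Cl2, rt, 1 h
Reagents that add atoms: 4-methylbenzenesulfinic acid Cc1ccc(cc1)S(=O)O
Why: The silyl-stabilised allyl anion adds to the aldehyde through the carbon remote from silicon (γ-selective carbonyl allylation) to give the vinylsilane (drawn Z; the E isomer reacts the same way in step 8), and SN1 exchange of the ortho-hydroxybenzylic OH by sulfinic acid gives a bench-stable, base-triggered ortho-quinone methide precursor whose racemic centre is erased in step 6.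

**Step 6**
Reactants: 7 2-hydroxy-3-(3-methylbut-2-en-1-yl)cyclohexa-2,5-diene-1,4-dione; 14 racemic sulfone
Product: 16 (3R)-3-[(1R,3Z)-1-(2-hydroxy-5-{[tri(propan-2-yl)silyl]oxy}phenyl)-3-methyl-4-(trimethylsilyl)but-3-en-1-yl]-3-(3-methylbut-2-en-1-yl)cyclohex-5-ene-1,2,4-trione, via ortho-quinone methide 15 (not isolated)
Conditions: 3-[[3,5-bis(trifluoromethyl)phenyl]amino]-4-[(6′-methoxycinchonan-9-yl)amino]cyclobut-3-ene-1,2-dione (10 mol%; 9-epi-quinine or 9-epi-quinidine series, pseudo-enantiomer chosen for 16), aq Na2CO3 (1.2 equiv), toluene, 0 °C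
Reagents that add atoms: none
Why: Base-induced 1,4-elimination of sulfinate gives ortho-quinone methide 15 without acid (so the allylic side chain does not eliminate), and the squaramide-bound enolate of 7 adds through its prenylated carbon (catalytic asymmetric conjugate addition to an ortho-quinone methide); the catalyst sets the benzylic centre and an oxa-[4+2]-like endo-oxygen approach places the side chain syn to the prenyl group at the new quaternary centre.

**Step 7**
Reactants: 16 trione
Product: 18 (4aS,9R,9aS)-4a,5,8-trihydroxy-9-[(2Z)-2-methyl-3-(trimethylsilyl)prop-2-en-1-yl]-9a-(3-methylbut-2-en-1-yl)-4a,9a-dihydro-1H-fluorene-1,4(9H)-dione, via tetrabutylammonium phenoxide 17 (not isolated)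
Conditions: Bu4NF (1.1 equiv), THF, −40 → 0 °C; then AcOH
Reagents that add atoms: none
Why: Fluoride frees the hydroquinone mono-phenoxide, whose ortho carbon adds 5-exo to the adjacent vicinal-dicarbonyl ketone (intramolecular phenoxide aldol, an ortho-hydroxyalkylation); the ring is cis-fused and the carbinol configuration, fixed by that fusion, is erased in step 8, while the vinylsilane is inert to these non-acidic conditions.

**Step 8**
Reactants: 18 α-ketol
Product: 20 CNP0513322.1 (target), via acyl ortho-quinone methide 19 (not isolated)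
Conditions: BF3·OEt2 (2 equiv), CH2Cl2, −78 → −20 °C; aq NaHCO3
Reagents that add atoms: none
Why: Proposed new method: BF3, helped by the ortho phenol, ionises the tertiary benzylic α-ketol to acyl ortho-quinone methide 19, an α-carbonyl cation (enolonium) equivalent with no β-hydrogen, which is captured 6-endo at the silicon-bearing carbon of the tethered vinylsilane from the only face the tether allows, so the quaternary bridgehead is set by the two existing stereocentres and β-silyl cation collapse fixes the alkene next to it; the closest known reactions are Overman vinylsilane-terminated cation cyclisations and Lewis-acid SN1 substitution of benzoin-type α-ketols by π-nucleophiles.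

## Compound list

1 | 1,2,4-trimethoxybenzene | COc1ccc(OC)c(OC)c1 | starting material
2 | 1-bromo-3-methylbut-2-ene (prenyl bromide) | CC(C)=CCBr | starting material
3 | (2,3,6-trimethoxyphenyl)lithium | [Li]c1c(OC)ccc(OC)c1OC | intermediate
4 | 1,2,4-trimethoxy-3-(3-methylbut-2-en-1-yl)benzene | COc1ccc(OC)c(CC=C(C)C)c1OC | intermediate
5 | 2-methoxy-3-(3-methylbut-2-en-1-yl)cyclohexa-2,5-diene-1,4-dione | COC1=C(CC=C(C)C)C(=O)C=CC1=O | intermediate
6 | sodium 3-(3-methylbut-2-en-1-yl)-1,4-dioxocyclohexa-2,5-dien-2-olate | [Na+].[O-]C1=C(CC=C(C)C)C(=O)C=CC1=O | intermediate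
7 | 2-hydroxy-3-(3-methylbut-2-en-1-yl)cyclohexa-2,5-diene-1,4-dione | OC1=C(CC=C(C)C)C(=O)C=CC1=O | intermediate
8 | 2,5-dihydroxybenzaldehyde | O=Cc1cc(O)ccc1O | starting material
9 | 2-hydroxy-5-{[tri(propan-2-yl)silyl]oxy}benzaldehyde | CC(C)[Si](Oc1ccc(O)c(C=O)c1)(C(C)C)C(C)C | intermediate
10 | trimethyl(2-methylprop-2-en-1-yl)silane | C=C(C)C[Si](C)(C)C | starting material
11 | [2-methyl-1-(trimethylsilyl)prop-2-en-1-yl]lithium | [Li]C(C(C)=C)[Si](C)(C)C | intermediate
12 | sodium 2-formyl-4-{[tri(propan-2-yl)silyl]oxy}phenolate | [Na+].[O-]c1ccc(O[Si](C(C)C)(C(C)C)C(C)C)cc1C=O | intermediate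
13 | racemic 2-[(3Z)-1-hydroxy-3-methyl-4-(trimethylsilyl)but-3-en-1-yl]-4-{[tri(propan-2-yl)silyl]oxy}phenol | OC(C/C(C)=C\[Si](C)(C)C)c1cc(O[Si](C(C)C)(C(C)C)C(C)C)ccc1O | intermediate
14 | racemic 2-[(3Z)-3-methyl-1-(4-methylbenzenesulfonyl)-4-(trimethylsilyl)but-3-en-1-yl]-4-{[tri(propan-2-yl)silyl]oxy}phenol | Cc1ccc(cc1)S(=O)(=O)C(C/C(C)=C\[Si](C)(C)C)c1cc(O[Si](C(C)C)(C(C)C)C(C)C)ccc1O | intermediate
15 | (6E)-6-[(3Z)-3-methyl-4-(trimethylsilyl)but-3-en-1-ylidene]-4-{[tri(propan-2-yl)silyl]oxy}cyclohexa-2,4-dien-1-one | O=C1C=CC(O[Si](C(C)C)(C(C)C)C(C)C)=C/C1=C\C/C(C)=C\[Si](C)(C)C | intermediate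
16 | (3R)-3-[(1R,3Z)-1-(2-hydroxy-5-{[tri(propan-2-yl)silyl]oxy}phenyl)-3-methyl-4-(trimethylsilyl)but-3-en-1-yl]-3-(3-methylbut-2-en-1-yl)cyclohex-5-ene-1,2,4-trione (open form; equilibrates with its cyclic hemiketal) | CC(C)=CC[C@@]1([C@H](C/C(C)=C\[Si](C)(C)C)c2cc(O[Si](C(C)C)(C(C)C)C(C)C)ccc2O)C(=O)C=CC(=O)C1=O | intermediate
17 | tetrabutylammonium 4-hydroxy-3-[(1R,3Z)-3-methyl-1-[(1R)-1-(3-methylbut-2-en-1-yl)-2,3,6-trioxocyclohex-4-en-1-yl]-4-(trimethylsilyl)but-3-en-1-yl]phenolate | CC(C)=CC[C@@]1([C@H](C/C(C)=C\[Si](C)(C)C)c2cc([O-])ccc2O)C(=O)C=CC(=O)C1=O.CCCC[N+](CCCC)(CCCC)CCCC | intermediate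
18 | (4aS,9R,9aS)-4a,5,8-trihydroxy-9-[(2Z)-2-methyl-3-(trimethylsilyl)prop-2-en-1-yl]-9a-(3-methylbut-2-en-1-yl)-4a,9a-dihydro-1H-fluorene-1,4(9H)-dione (ring fusion cis; ketol OH, prenyl and side chain on the same face) | CC(C)=CC[C@@]12C(=O)C=CC(=O)[C@]1(O)c1c(O)ccc(O)c1[C@H]2C/C(C)=C\[Si](C)(C)C | intermediate
19 | (9R,9aS)-8-hydroxy-9-[(2Z)-2-methyl-3-(trimethylsilyl)prop-2-en-1-yl]-9a-(3-methylbut-2-en-1-yl)-9,9a-dihydro-1H-fluorene-1,4,5-trione (acyl ortho-quinone methide) | CC(C)=CC[C@@]12C(=O)C=CC(=O)C1=C1C(=O)C=CC(O)=C1[C@H]2C/C(C)=C\[Si](C)(C)C | intermediate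
20 | CNP0513322.1: the hydrofluorenedione of 18 with positions 4a and 9 joined by a CH=C(CH3)–CH2 bridge (vinyl CH on C4a), 5,8-dihydroxy, 9a-prenyl; prenylated quaternary carbon S, aryl/vinyl quaternary bridgehead R, benzylic bridgehead R | CC(C)=CC[C@@]12C(=O)C=CC(=O)[C@@]13C=C(C)C[C@@H]2c1c(O)ccc(O)c13 | target

## Step count and risks

Total steps: 8. Longest linear sequence: 6 (steps 1, 2, 3, 6, 7, 8).

**Step 6 (selectivity of the ortho-quinone methide addition).** The nucleophile is a fully substituted, very acidic enol, and both the enantioselectivity and the syn relationship of side chain and prenyl group rest on analogy. Fallback: it sets out from 7 and 14. The same base-triggered addition is run without a chiral catalyst (Na2CO3, Bu4NBr, toluene/H2O), giving trione 16 together with the enantiomeric trione F1. The racemate is resolved by preparative chromatography on a chiral stationary phase, and the route is rejoined at 16.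

**Step 7 (phenoxide ring closure).** The naked phenoxide could add instead to the enedione double bond of ring A, or the benzylic bond could open by retro-addition. Fallback: it sets out from 16. Desilylation under acidic fluoride (HF·pyridine, THF, 0 °C) gives the free hydroquinone trione F2, which is isolated. Its magnesium phenolate (MgBr2·OEt2, Et3N, CH2Cl2, −20 °C) then closes the ring by chelate-templated ortho-hydroxyalkylation, the magnesium bridging the phenolate oxygen and the dione carbonyl so that only that carbonyl carbon is delivered to the ortho position. The route is rejoined at 18.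

**Step 8 (ionisation and vinylsilane capture).** The neighbouring carbonyl retards ionisation, and protodesilylation or α-ketol rearrangement may compete. Fallback: it sets out from 18. The C4 carbonyl next to the ketol is masked together with the neighbouring phenol as a cyclic mixed methyl ketal (HC(OMe)3, pyridinium p-toluenesulfonate, MeOH), giving the cyclic ketal F3. Without the adjacent carbonyl the tertiary benzylic alcohol ionises as an ordinary benzylic cation (BF3·OEt2, CH2Cl2, −78 °C), and the vinylsilane closes the bridge to the bridged ketal F4. Aqueous HCl/THF then unmasks ketone and phenol, and the route ends at 20.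

## Further compounds

F1 | step 6 | (3S)-3-[(1S,3Z)-1-(2-hydroxy-5-{[tri(propan-2-yl)silyl]oxy}phenyl)-3-methyl-4-(trimethylsilyl)but-3-en-1-yl]-3-(3-methylbut-2-en-1-yl)cyclohex-5-ene-1,2,4-trione (enantiomer of 16) | CC(C)=CC[C@]1([C@@H](C/C(C)=C\[Si](C)(C)C)c2cc(O[Si](C(C)C)(C(C)C)C(C)C)ccc2O)C(=O)C=CC(=O)C1=O
F2 | step 7 | (3R)-3-[(1R,3Z)-1-(2,5-dihydroxyphenyl)-3-methyl-4-(trimethylsilyl)but-3-en-1-yl]-3-(3-methylbut-2-en-1-yl)cyclohex-5-ene-1,2,4-trione | CC(C)=CC[C@@]1([C@H](C/C(C)=C\[Si](C)(C)C)c2cc(O)ccc2O)C(=O)C=CC(=O)C1=O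
F3 | step 8 | cyclic mixed methyl ketal of 18 (the C4 carbonyl and the C5 phenol oxygen form a 2-methoxy-2,3-dihydrobenzofuran ring; ketal carbon configuration not defined) | CC(C)=CC[C@@]12C(=O)C=CC3(OC)Oc4ccc(O)c([C@H]2C/C(C)=C\[Si](C)(C)C)c4[C@]13O
F4 | step 8 | cyclic mixed methyl ketal of 20 (same ketal as in F3 on the bridged skeleton) | CC(C)=CC[C@@]12C(=O)C=CC3(OC)Oc4ccc(O)c5c4[C@]13C=C(C)C[C@@H]25
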